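**Plan of the synthesis**

Chain numbering: C1 = OCH2, C2=C3(CH3), C4 = carbinol carbon, C5=C6, C7 = C(CH3)2OOH.
- **Cuts:** first C7–OO, with the alkene returned from C5=C6 to C6=C7 and the C4 oxygen re-closed onto C5. Then the C1–O bond to the coumarin 4-oxygen, then C4–C5 together with C5–O of the oxirane, and last the two bonds to the lactone carbonyl carbon of the pyranone ring.
- **Enabling feature:** the C4 hydroxyl and the tertiary C7 hydroperoxide stand 1,4 to each other across the E C5=C6 double bond. A C4–C5 oxirane whose C5 bears a 2-methylprop-1-enyl group (C6=C7Me2) leaves this pattern when it is opened at the far alkene terminus.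
- **Forward order:** the pyranone ring is closed on a bought o-hydroxyacetophenone. Separately, prenol becomes a C5 allylic bromide, which as a chiral sulfonium ylide is joined to prenal at C4–C5 with closure of the oxirane. The C10 chain is then tied to the coumarin 4-oxygen, and H2O2 opens the oxirane last.
- **Stereochemistry:** C4, the only stereocentre, is the ylide carbon and takes its configuration from the enantiopure bicyclic sulfide. Its C–O bond is never broken again, and C5 ends as sp2. E C2=C3 comes from the SeO2 oxidation and E C5=C6 from allylic strain in the opening.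

Key step: step 9

Assumption: the sense of induction follows the usual model for this sulfide (sulfur alkylated on its exo lone pair, ylide substituent turned away from the ring carbons, aldehyde approaching on the CH side and not the CMe2 side), which predicts the S oxirane carbon from the (1S,4S,5S)-sulfide; should the antipode result, the equally available (1R,4R,5R)-sulfide is taken instead.

Step 1
Reactants: 1 2'-hydroxy-6'-methylacetophenone; 2 diethyl carbonate
Product: 4 4-hydroxy-5-methylcoumarin, via beta-keto ester 3 (not isolated)
Conditions: NaH, toluene, reflux; then aq. HCl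
Reagents that add atoms: none
Why: Crossed Claisen condensation of the ketone enolate with the non-enolisable carbonate gives keto ester 3, whose ester group is then attacked by the neighbouring phenoxide (lactonisation), the standard entry to 4-hydroxycoumarins, driven by deprotonation of the acidic product.

Step 2
Reactants: 5 3-methylbut-2-en-1-ol (prenol)
Product: 6 tert-butyl[(3-methylbut-2-en-1-yl)oxy]diphenylsilane (prenyl TBDPS ether)
Conditions: TBDPSCl, imidazole, CH2Cl2, 0 °C to rt
Reagents that add atoms: tert-butyl(chloro)diphenylsilane, CC(C)(C)[Si](Cl)(c1ccccc1)c1ccccc1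
Why: Standard silylation of a primary alcohol; the TBDPS ether is chosen because it withstands SeO2/t-BuOOH, the Appel reagent and cold aqueous KOH, and because a silanolate is a poor leaving group for vinylogous elimination from the later ylide.

Step 3
Reactants: 6 prenyl TBDPS ether
Product: 8 (E)-4-[(tert-butyldiphenylsilyl)oxy]-2-methylbut-2-en-1-ol, via enal 7 (not isolated)
Conditions: SeO2 (cat.), t-BuOOH, salicylic acid (cat.), CH2Cl2, rt; crude product, NaBH4, MeOH, 0 °C
Reagents that add atoms: tert-butyl hydroperoxide, CC(C)(C)OO (one oxygen atom, relayed by the SeO2 catalyst)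
Why: Riley allylic oxidation in its catalytic form proceeds by ene reaction and [2,3]-sigmatropic shift and oxidises only the methyl group trans to the CH2OSi chain, which fixes E C2=C3; the part over-oxidised to enal 7 is returned to 8 by 1,2-reduction with borohydride.

Step 4
Reactants: 8 (E)-4-[(tert-butyldiphenylsilyl)oxy]-2-methylbut-2-en-1-ol
Product: 9 {[(E)-4-bromo-3-methylbut-2-en-1-yl]oxy}(tert-butyl)diphenylsilane
Conditions: CBr4, PPh3, CH2Cl2, 0 °C
Reagents that add atoms: carbon tetrabromide, BrC(Br)(Br)Br
Why: Appel reaction, in which bromide displaces the oxyphosphonium ion by SN2 at the primary allylic carbon under neutral conditions, so the E alkene and the silyl ether are kept.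

Step 5
Reactants: 9 allylic bromide; 10 (1S,4S,5S)-4,7,7-trimethyl-6-thiabicyclo[3.2.1]octane (isothiocineole of the (S)-limonene series)
Product: 11 (1S,4S,5S,6S)-6-{(E)-4-[(tert-butyldiphenylsilyl)oxy]-2-methylbut-2-en-1-yl}-4,7,7-trimethyl-6-thiabicyclo[3.2.1]octan-6-ium trifluoromethanesulfonate
Conditions: LiOTf, CH2Cl2/H2O, rt
Reagents that add atoms: lithium trifluoromethanesulfonate, [Li+].[O-]S(=O)(=O)C(F)(F)F
Why: SN2 S-alkylation of the sulfide by the primary allylic bromide is made irreversible by exchange of bromide for non-nucleophilic triflate in the two-phase medium, and only the exo lone pair of sulfur (on the side of the CH2 bridge) is open, so a single configuration at sulfur should result.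

Step 6
Reactants: 11 allylic sulfonium triflate; 12 3-methylbut-2-enal (prenal)
Product: 14 tert-butyl({(E)-3-[(2S,3S)-3-(2-methylprop-1-en-1-yl)oxiran-2-yl]but-2-en-1-yl}oxy)diphenylsilane (silyl-protected trans divinyl epoxide), via sulfonium ylide 13 (not isolated)
Conditions: KOH, 12 (excess), MeCN/H2O 9:1, 0 °C; chromatography on Et3N-washed SiO2
Reagents that add atoms: none
Why: Asymmetric Johnson–Corey–Chaykovsky epoxidation, known for 2-substituted allylic salts of this sulfide and for enals: the rigid bicycle fixes the conformation and open face of the semistabilised ylide 13, so 1,2-addition to the enal and anti-periplanar closure with loss of the sulfide set C4 (the ylide carbon) as S, the protic medium keeps betaine formation irreversible, the anti betaine gives the trans arrangement at C5, and any cis isomer would carry the same C4 configuration and lose C5 later.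

Step 7
Reactants: 14 silyl-protected divinyl epoxide
Product: 15 (E)-3-[(2S,3S)-3-(2-methylprop-1-en-1-yl)oxiran-2-yl]but-2-en-1-ol
Conditions: TBAF, THF, 0 °C to rt; neutral aqueous work-up
Reagents that add atoms: none
Why: Fluoride-induced Si–O cleavage runs under basic, acid-free conditions to which the oxirane and both alkenes are inert, and the E geometry holds the C1 alkoxide away from the oxirane.

Step 8
Reactants: 4 4-hydroxy-5-methylcoumarin; 15 epoxy allylic alcohol
Product: 16 5-methyl-4-({(E)-3-[(2S,3S)-3-(2-methylprop-1-en-1-yl)oxiran-2-yl]but-2-en-1-yl}oxy)-2H-chromen-2-one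
Conditions: PPh3, DIAD, THF, 0 °C (betaine preformed, then 4, then 15), to rt
Reagents that add atoms: none
Why: Mitsunobu reaction, in which the acidic enol 4 protonates the betaine and its 4-oxygen displaces the primary allylic oxyphosphonium ion by SN2, a mode known to favour O- over C3-alkylation of 4-hydroxycoumarins and 4-hydroxypyrones; no stereocentre is touched and the near-neutral medium spares the oxirane.

Step 9
Reactants: 16 coumarinyl ether of the divinyl epoxide; 17 hydrogen peroxide
Product: 18 4-{[(2E,4R,5E)-7-hydroperoxy-4-hydroxy-3,7-dimethylocta-2,5-dien-1-yl]oxy}-5-methyl-2H-chromen-2-one (CNP0299358.1)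
Conditions: anhydrous H2O2 in Et2O (ca. 10 equiv), Yb(OTf)3 (5 mol %), Et2O/THF, −40 to −10 °C; Et3N, cold aq. NaHCO3 (no reductive quench)
Reagents that add atoms: none
Why: Proposed new method: Yb(III) binds the oxirane oxygen and loosens the C5–O bond, the charge being spread over an allyl unit from C5 to the dimethyl-substituted C7, and H2O2 in large excess bonds to C7 while the alkene shifts from C6=C7 to C5=C6 and the C4 oxygen is set free as the hydroxyl group (SN1'/SN2' opening). The closest known reaction types are the Mo(VI)-, heteropolyacid- and SbCl3-catalysed 1,2-perhydrolysis of epoxides to beta-hydroxy hydroperoxides and the acid-catalysed 1,4-solvolysis of vinyl epoxides by water and alcohols, and kinetic capture of 1,1-dimethylallyl cations at the tertiary end is familiar from the solvolysis of prenyl halides. No ring is closed (the oxirane opens) and no stereocentre is made, since C7 carries two methyl groups; the C4–O bond is not touched, so the S oxirane carbon becomes the R carbinol only through a change in CIP ranking (C5 falls below C3 once it has lost its oxygen). Three selectivities are needed: C5–O over C4–O cleavage and 1,4- over 1,2-capture are both secured by the gem-dimethyl terminus (ionisation at C4 would push charge onto secondary C2 beside the electron-poor CH2O-coumarinyl group), and E geometry is secured by A(1,3) strain between the Z methyl on C7 and the C5 substituent, which turns C4 outward in the conformer that aligns C5–O with the pi system, whichever epoxide diastereomer is used. The strained oxirane should ionise far more readily than the bis-allylic alcohol of the product or the allyl coumarinyl ether, hence the weak Lewis acid and low temperature, and a lanthanide triflate is preferred to Mo(VI) catalysts because these, together with a hydroperoxide, would epoxidise the allylic alcohol being formed. The excess of H2O2 should also outrun proton loss from the cation and attack of the product hydroperoxide on a second oxirane.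

**Compound list**

1 | 2'-hydroxy-6'-methylacetophenone | CC(=O)c1c(C)cccc1O | starting material
2 | diethyl carbonate | CCOC(=O)OCC | starting material
3 | ethyl 3-(2-hydroxy-6-methylphenyl)-3-oxopropanoate (not isolated) | CCOC(=O)CC(=O)c1c(C)cccc1O | intermediate
4 | 4-hydroxy-5-methylcoumarin | Cc1cccc2oc(=O)cc(O)c12 | intermediate
5 | 3-methylbut-2-en-1-ol (prenol) | CC(C)=CCO | starting material
6 | tert-butyl[(3-methylbut-2-en-1-yl)oxy]diphenylsilane | CC(C)=CCO[Si](c1ccccc1)(c1ccccc1)C(C)(C)C | intermediate
7 | (E)-4-[(tert-butyldiphenylsilyl)oxy]-2-methylbut-2-enal (not isolated) | C/C(C=O)=C\CO[Si](c1ccccc1)(c1ccccc1)C(C)(C)C | intermediate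
8 | (E)-4-[(tert-butyldiphenylsilyl)oxy]-2-methylbut-2-en-1-ol | C/C(CO)=C\CO[Si](c1ccccc1)(c1ccccc1)C(C)(C)C | intermediate
9 | {[(E)-4-bromo-3-methylbut-2-en-1-yl]oxy}(tert-butyl)diphenylsilane | C/C(CBr)=C\CO[Si](c1ccccc1)(c1ccccc1)C(C)(C)C | intermediate
10 | (1S,4S,5S)-4,7,7-trimethyl-6-thiabicyclo[3.2.1]octane (isothiocineole; bought, or one step from (S)-limonene, sulfur and gamma-terpinene; recovered in step 6) | C[C@H]1CC[C@H]2C[C@@H]1SC2(C)C | starting material
11 | (1S,4S,5S,6S)-6-{(E)-4-[(tert-butyldiphenylsilyl)oxy]-2-methylbut-2-en-1-yl}-4,7,7-trimethyl-6-thiabicyclo[3.2.1]octan-6-ium triflate | C[C@H]1CC[C@H]2C[C@@H]1[S@+](C/C(C)=C/CO[Si](c1ccccc1)(c1ccccc1)C(C)(C)C)C2(C)C.[O-]S(=O)(=O)C(F)(F)F | intermediate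
12 | 3-methylbut-2-enal (prenal) | CC(C)=CC=O | starting material
13 | allylic sulfonium ylide derived from 11 (not isolated) | C[C@H]1CC[C@H]2C[C@@H]1[S@+]([CH-]/C(C)=C/CO[Si](c1ccccc1)(c1ccccc1)C(C)(C)C)C2(C)C | intermediate
14 | tert-butyl({(E)-3-[(2S,3S)-3-(2-methylprop-1-en-1-yl)oxiran-2-yl]but-2-en-1-yl}oxy)diphenylsilane | C/C(=C\CO[Si](c1ccccc1)(c1ccccc1)C(C)(C)C)[C@@H]1O[C@H]1C=C(C)C | intermediate
15 | (E)-3-[(2S,3S)-3-(2-methylprop-1-en-1-yl)oxiran-2-yl]but-2-en-1-ol | C/C(=C\CO)[C@@H]1O[C@H]1C=C(C)C | intermediate
16 | 5-methyl-4-({(E)-3-[(2S,3S)-3-(2-methylprop-1-en-1-yl)oxiran-2-yl]but-2-en-1-yl}oxy)-2H-chromen-2-one | C/C(=C\COc1cc(=O)oc2cccc(C)c12)[C@@H]1O[C@H]1C=C(C)C | intermediate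
17 | hydrogen peroxide (bought as aqueous solution, taken into Et2O and dried over MgSO4 before use) | OO | starting material
18 | 4-{[(2E,4R,5E)-7-hydroperoxy-4-hydroxy-3,7-dimethylocta-2,5-dien-1-yl]oxy}-5-methyl-2H-chromen-2-one | C/C(=C\COc1cc(=O)oc2cccc(C)c12)[C@H](O)/C=C/C(C)(C)OO | target

**Step count**

Total step count: 9. Longest linear sequence: 8 steps (5 to 18, steps 2 to 9); step 1 is the convergent branch.

**Steps most likely to fail**

1. **Step 9 (new method).**
   - What may go wrong: capture of the peroxide at C5 instead of C7, proton loss from a C7 methyl group, renewed ionisation at the doubly allylic C4, or acid-induced Hock-type cleavage of the hydroperoxide.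
   - Fallback: it uses known chemistry only, sets out from 4 and 5 and returns at 18.
   - Mitsunobu etherification of 4 with prenol 5 should give 5-methyl-4-(prenyloxy)coumarin F1. Catalytic SeO2/t-BuOOH oxidation at room temperature should give the E allylic alcohol F2, and MnO2 the E enal F3.
   - Brown allylation with the B-allyldiisopinocampheylborane derived from (−)-alpha-pinene (−78 °C, non-basic oxidative work-up) should give the (R)-homoallylic alcohol F4. This follows the known sense of induction with conjugated and aromatic aldehydes.
   - Cross-metathesis with 2-methylbut-2-ene (second-generation Grubbs catalyst) should turn the vinyl end into the prenyl carbinol F5.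
   - The Schenck ene reaction of F5 with singlet oxygen (O2, tetraphenylporphyrin, visible light, CH2Cl2, 0 °C) attacks the electron-rich C6=C7 alkene and gives 18 where hydrogen is taken from C5. Hydrogen abstraction is divided between the C5 methylene and the methyl groups, so a chromatographic separation is needed.

2. **Step 6.**
   - What may go wrong: erosion of facial selectivity with a non-aryl ylide, vinylogous loss of silanolate from the ylide, base-induced self-condensation of the enal, or thermal Cope rearrangement of any cis-divinyl epoxide.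
   - Fallback: it sets out from 8 and returns at 14.
   - MnO2 oxidation of 8 gives enal 7 (now isolated). Horner–Wadsworth–Emmons olefination with triethyl phosphonoacetate/NaH gives the ethyl (2E,4E)-dienoate F6, and DIBAL-H reduction the dienol F7.
   - Sharpless asymmetric epoxidation of the hydroxyl-bearing alkene [Ti(OiPr)4, L-(+)-diethyl tartrate, t-BuOOH, 4 Å sieves, −20 °C] gives the (2S,3S)-epoxy alcohol F8.
   - Parikh–Doering oxidation gives the epoxy aldehyde F9, and Wittig olefination with isopropylidenetriphenylphosphorane gives 14. Both oxirane carbons are then set by the tartrate and no sulfur ylide is needed.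

3. **Step 8.**
   - What may go wrong: alkylation at C3 or at the lactone carbonyl oxygen of the ambident coumarin, protonation and opening of the oxirane by the acidic partner, or allylic transposition.
   - Fallback: it sets out from 4 (with 15) and returns at 16, with the polarity reversed.
   - POCl3 converts 4 into 4-chloro-5-methylcoumarin F10. The sodium alkoxide of 15 (NaH, THF, 0 °C) then replaces chloride by addition–elimination at the coumarin C4. The coumarin is now the electrophile, so neither an ambident nucleophile nor an acid meets the epoxide.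

**Further compounds**

F1 | step 9 | 5-methyl-4-[(3-methylbut-2-en-1-yl)oxy]-2H-chromen-2-one | CC(C)=CCOc1cc(=O)oc2cccc(C)c12
F2 | step 9 | 4-{[(E)-4-hydroxy-3-methylbut-2-en-1-yl]oxy}-5-methyl-2H-chromen-2-one | C/C(CO)=C\COc1cc(=O)oc2cccc(C)c12
F3 | step 9 | (E)-2-methyl-4-[(5-methyl-2-oxo-2H-chromen-4-yl)oxy]but-2-enal | C/C(C=O)=C\COc1cc(=O)oc2cccc(C)c12
F4 | step 9 | 4-{[(2E,4R)-4-hydroxy-3-methylhepta-2,6-dien-1-yl]oxy}-5-methyl-2H-chromen-2-one | C/C(=C\COc1cc(=O)oc2cccc(C)c12)[C@H](O)CC=C
F5 | step 9 | 4-{[(2E,4R)-4-hydroxy-3,7-dimethylocta-2,6-dien-1-yl]oxy}-5-methyl-2H-chromen-2-one | C/C(=C\COc1cc(=O)oc2cccc(C)c12)[C@H](O)CC=C(C)C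
F6 | step 6 | ethyl (2E,4E)-6-[(tert-butyldiphenylsilyl)oxy]-4-methylhexa-2,4-dienoate | C/C(=C\CO[Si](c1ccccc1)(c1ccccc1)C(C)(C)C)/C=C/C(=O)OCC
F7 | step 6 | (2E,4E)-6-[(tert-butyldiphenylsilyl)oxy]-4-methylhexa-2,4-dien-1-ol | C/C(=C\CO[Si](c1ccccc1)(c1ccccc1)C(C)(C)C)/C=C/CO
F8 | step 6 | [(2S,3S)-3-{(E)-4-[(tert-butyldiphenylsilyl)oxy]but-2-en-2-yl}oxiran-2-yl]methanol | C/C(=C\CO[Si](c1ccccc1)(c1ccccc1)C(C)(C)C)[C@@H]1O[C@H]1CO
F9 | step 6 | (2R,3S)-3-{(E)-4-[(tert-butyldiphenylsilyl)oxy]but-2-en-2-yl}oxirane-2-carbaldehyde | C/C(=C\CO[Si](c1ccccc1)(c1ccccc1)C(C)(C)C)[C@@H]1O[C@H]1C=O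
F10 | step 8 | 4-chloro-5-methyl-2H-chromen-2-one | Cc1cccc2oc(=O)cc(Cl)c12
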